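## Retrosynthetic overview

1. Enabling feature (chromane numbering; side chain C1'–C8' counted from C2; ring A = arene, ring B = dihydropyran). O1 sits on C2, and C2 is β to side-chain carbon C2' and carries C3 as its γ-carbon. C3, C2, the 2-methyl group, C1' and C2' are therefore the five carbons of 3-methylbut-2-enal. Ring A with C4, O1, the 5-methyl group and the 7-oxygen is 2,4-dihydroxy-6-methylbenzaldehyde.
2. Key disconnection: O1–C2, an oxa-Michael closure of ring B on a chiral iminium ion. It is preceded in the same flask by C3–C4, a vinylogous aldol addition of the dienamine. C4 and C2' are held one oxidation level too high and lock each other as a temporary lactol ring C.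
3. Ring C and the C4 oxygen are then removed (NaBH4, then Et3SiH/CF3CO2H). C2' stays as CH2OH and becomes CH2I.
4. C2'–C3' is made last by alkyl–alkenyl Negishi coupling with methyl (2Z,6E)-7-iodo-2,6-dimethylhepta-2,6-dienoate. Its E olefin comes from carboalumination and its Z enoate from Still–Gennari olefination.
5. Order of rings: ring A is bought, rings B and C form together in the key step, and ring C is opened again in the next step.

Key step: step 2

Assumption: the sense of induction in step 2 is taken from known diarylprolinol silyl ether catalysed aldol/oxa-Michael reactions of salicylaldehydes; should a first run show the mirror-image sense, the (R)-amine is used and nothing else changes.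

## Route

Step 1
Reactants: 1 2,4-dihydroxy-6-methylbenzaldehyde
Product: 2 2-hydroxy-6-methyl-4-(triisopropylsilyloxy)benzaldehyde
Conditions: i-Pr3SiCl (1.05 equiv), imidazole (2 equiv), CH2Cl2, 0 °C to rt
Reagents that add atoms: chlorotriisopropylsilane, CC(C)[Si](Cl)(C(C)C)C(C)C
Why: Chemoselective O-silylation, in which the ortho hydroxyl is held in a hydrogen bond to the formyl oxygen so that only the freer para hydroxyl should react; no stereocenter is formed.

Step 2
Reactants: 2 2-hydroxy-6-methyl-4-(triisopropylsilyloxy)benzaldehyde; 3 3-methylbut-2-enal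
Product: 7 bridged lactol (2S,6S)-2,7-dimethyl-9-(triisopropylsilyloxy)-3,4-dihydro-2H,6H-2,6-methano-1,5-benzodioxocin-4-ol, via dienamine 4 (not isolated), via aldol iminium ion 5 (not isolated), via hydroxy aldehyde 6 (not isolated)
Conditions: (S)-2-{bis[3,5-bis(trifluoromethyl)phenyl](trimethylsilyloxy)methyl}pyrrolidine (30 mol%), PhCO2H (30 mol%), toluene, rt; 3 (2 equiv) added in portions
Reagents that add atoms: none
Why: The amine condenses with 3 and loss of a γ-methyl proton gives dienamine 4, whose terminal CH2 adds to the formyl carbon of 2 (vinylogous aldol, C3–C4 bond) and regenerates the conjugated iminium ion 5, in which the only free phenol oxygen can reach the β-carbon through a six-membered transition state. Oxa-Michael addition of that oxygen to the β-carbon forms the O1–C2 bond and closes ring B in the 6-exo-trig mode; hydrolysis of the resulting enamine releases 6 and the catalyst, and the C4 hydroxyl adds to the aldehyde (6-exo-trig) to close the temporary ring C of lactol 7. The closest known reaction type is the diarylprolinol silyl ether catalysed domino aldol/oxa-Michael reaction of salicylaldehydes with β-methyl enals, which builds 2,2-dialkylchromans with a quaternary C2. C2 is set by the catalyst, because the (S)-amine should induce the same sense as it does in that reaction, placing the CH2CHO arm and the methyl group as the target needs; C4 is set by the bridge, since only the isomer with the C4 oxygen cis to the acetaldehyde arm can lactolise and the aldol step is reversible, while the anomeric carbon stays a mixture that is erased in step 3. The step needs γ- over α-attack of the dienamine and cross- over self-condensation of 3; both γ-methyl groups of 3 lead to the same dienamine, aldehyde 2 cannot enolise, lactol 7 drains the equilibria, 3 is added slowly, and silylation of the para oxygen leaves O1 as the only nucleophile.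

Step 3
Reactants: 7 bridged lactol
Product: 8 (2R,4S)-2-(2-hydroxyethyl)-2,5-dimethyl-7-(triisopropylsilyloxy)chroman-4-ol
Conditions: NaBH4, MeOH/THF, 0 °C
Reagents that add atoms: none
Why: Borohydride reduction of the ring-opened hydroxy aldehyde tautomer of the lactol should remove ring C and the anomeric mixture while C2 and C4 stay untouched (the descriptor at C2 changes only through the priority rules).

Step 4
Reactants: 8 (2R,4S)-2-(2-hydroxyethyl)-2,5-dimethyl-7-(triisopropylsilyloxy)chroman-4-ol
Product: 9 2-[(2S)-2,5-dimethyl-7-(triisopropylsilyloxy)chroman-2-yl]ethanol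
Conditions: Et3SiH (3 equiv), CF3CO2H, CH2Cl2, -20 to 0 °C; aq NaHCO3/MeOH work-up
Reagents that add atoms: none
Why: Ionic hydrogenation, in which acid ionises only the C4 hydroxyl (its cation is stabilised by the ortho ring oxygen and the para silyloxy group) and Et3SiH delivers hydride, erasing the auxiliary C4 stereocenter while the quaternary C2 cannot epimerise.

Step 5
Reactants: 9 2-[(2S)-2,5-dimethyl-7-(triisopropylsilyloxy)chroman-2-yl]ethanol
Product: 10 (2S)-2-(2-iodoethyl)-2,5-dimethyl-7-(triisopropylsilyloxy)chromane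
Conditions: I2, PPh3, imidazole, CH2Cl2, 0 °C to rt
Reagents that add atoms: iodine, II
Why: Appel-type iodination (Garegg–Samuelsson conditions) of an unhindered primary alcohol by SN2 displacement of the oxyphosphonium ion, remote from C2.

Step 6
Reactants: 11 pent-4-yn-1-ol
Product: 13 (E)-5-iodo-4-methylpent-4-en-1-ol, via alkenylalane 12 (not isolated)
Conditions: AlMe3 (3 equiv), Cp2ZrCl2 (25 mol%), CH2Cl2, 0 °C to rt; then I2, THF, -30 to 0 °C
Reagents that add atoms: trimethylaluminium, C[Al](C)C; iodine, II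
Why: Negishi zirconium-catalysed carboalumination adds methyl and aluminium syn across the terminal alkyne with aluminium at the terminus, and iodinolysis with retention should give the E trisubstituted alkenyl iodide.

Step 7
Reactants: 13 (E)-5-iodo-4-methylpent-4-en-1-ol
Product: 14 (E)-5-iodo-4-methylpent-4-enal
Conditions: PhI(OAc)2 (1.1 equiv), 2,2,6,6-tetramethylpiperidin-1-oxyl (TEMPO, 10 mol%), CH2Cl2, rt
Reagents that add atoms: none
Why: Oxoammonium-mediated alcohol oxidation stops at the aldehyde and leaves the alkenyl iodide and its geometry untouched.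

Step 8
Reactants: 15 methyl 2-[bis(2,2,2-trifluoroethoxy)phosphoryl]acetate
Product: 17 methyl 2-[bis(2,2,2-trifluoroethoxy)phosphoryl]propanoate (racemic), via potassium phosphonoacetate anion 16 (not isolated)
Conditions: KOt-Bu (1.0 equiv), THF, 0 °C; then MeI, 0 °C to rt
Reagents that add atoms: iodomethane, CI
Why: C-alkylation of the stabilised phosphonoacetate anion, held at monomethylation by one equivalent of base; the new stereocenter is of no consequence because it is planarised in step 9.

Step 9
Reactants: 17 methyl 2-[bis(2,2,2-trifluoroethoxy)phosphoryl]propanoate; 14 (E)-5-iodo-4-methylpent-4-enal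
Product: 19 methyl (2Z,6E)-7-iodo-2,6-dimethylhepta-2,6-dienoate, via potassium phosphonopropanoate anion 18 (not isolated)
Conditions: 17, KN(SiMe3)2, 18-crown-6, THF, -78 °C; then 14, -78 °C
Reagents that add atoms: none
Why: Still–Gennari olefination, in which the electron-poor bis(trifluoroethyl) phosphonate with a dissociated potassium ion makes collapse of the kinetic adduct faster than its reversal and should give the Z 2-methyl enoate.

Step 10
Reactants: 10 (2S)-2-(2-iodoethyl)-2,5-dimethyl-7-(triisopropylsilyloxy)chromane; 19 methyl (2Z,6E)-7-iodo-2,6-dimethylhepta-2,6-dienoate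
Product: 21 methyl (2Z,6E)-9-[(2R)-2,5-dimethyl-7-(triisopropylsilyloxy)chroman-2-yl]-2,6-dimethylnona-2,6-dienoate, via alkylzinc iodide 20 (not isolated)
Conditions: 10, Zn dust (activated with BrCH2CH2Br and Me3SiCl, 5 mol% each), LiCl, THF, 40 °C; then 19, PdCl2(dppf) (5 mol%), THF, rt to 40 °C
Reagents that add atoms: none
Why: Negishi alkyl–alkenyl coupling, in which zinc inserts into the primary C–I bond, oxidative addition of the alkenyl iodide to zerovalent palladium and reductive elimination both proceed with retention so that the E olefin, the Z enoate and C2 are carried over, and the wide-bite-angle dppf ligand should outrun β-hydride elimination.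

Step 11
Reactants: 21 methyl (2Z,6E)-9-[(2R)-2,5-dimethyl-7-(triisopropylsilyloxy)chroman-2-yl]-2,6-dimethylnona-2,6-dienoate
Product: 22 methyl (2Z,6E)-9-[(2R)-7-hydroxy-2,5-dimethylchroman-2-yl]-2,6-dimethylnona-2,6-dienoate
Conditions: Bu4NF (1.1 equiv), AcOH (1.2 equiv), THF, 0 °C
Reagents that add atoms: none
Why: Fluoride-driven cleavage of the aryl silyl ether, buffered with AcOH so that the phenoxide neither attacks the ester nor isomerises the Z enoate.

## Compound list

1 | 2,4-dihydroxy-6-methylbenzaldehyde | Cc1cc(O)cc(O)c1C=O | starting material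
2 | 2-hydroxy-6-methyl-4-(triisopropylsilyloxy)benzaldehyde | Cc1cc(O[Si](C(C)C)(C(C)C)C(C)C)cc(O)c1C=O | intermediate
3 | 3-methylbut-2-enal | CC(C)=CC=O | starting material
4 | dienamine, (S)-1-[(1E)-3-methylbuta-1,3-dienyl]-2-{bis[3,5-bis(trifluoromethyl)phenyl](trimethylsilyloxy)methyl}pyrrolidine | C=C(C)/C=C/N1CCC[C@H]1C(O[Si](C)(C)C)(c1cc(C(F)(F)F)cc(C(F)(F)F)c1)c1cc(C(F)(F)F)cc(C(F)(F)F)c1 | intermediate
5 | aldol iminium ion (benzoate) of (2E,5S)-5-hydroxy-5-[2-hydroxy-6-methyl-4-(triisopropylsilyloxy)phenyl]-3-methylpent-2-enal with the (S)-amine | C/C(C[C@H](O)c1c(C)cc(O[Si](C(C)C)(C(C)C)C(C)C)cc1O)=C\C=[N+]1CCC[C@H]1C(O[Si](C)(C)C)(c1cc(C(F)(F)F)cc(C(F)(F)F)c1)c1cc(C(F)(F)F)cc(C(F)(F)F)c1.[O-]C(=O)c1ccccc1 | intermediate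
6 | 2-[(2S,4S)-4-hydroxy-2,5-dimethyl-7-(triisopropylsilyloxy)chroman-2-yl]acetaldehyde | O=CC[C@]1(C)C[C@H](O)c2c(C)cc(O[Si](C(C)C)(C(C)C)C(C)C)cc2O1 | intermediate
7 | bridged lactol, (2S,6S)-2,7-dimethyl-9-(triisopropylsilyloxy)-3,4-dihydro-2H,6H-2,6-methano-1,5-benzodioxocin-4-ol (chromane C4–O joined to C2–CH2 through O–CH(OH); anomeric carbon a mixture) | C[C@]12C[C@H](OC(O)C1)c1c(C)cc(O[Si](C(C)C)(C(C)C)C(C)C)cc1O2 | intermediate
8 | (2R,4S)-2-(2-hydroxyethyl)-2,5-dimethyl-7-(triisopropylsilyloxy)chroman-4-ol | OCC[C@]1(C)C[C@H](O)c2c(C)cc(O[Si](C(C)C)(C(C)C)C(C)C)cc2O1 | intermediate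
9 | 2-[(2S)-2,5-dimethyl-7-(triisopropylsilyloxy)chroman-2-yl]ethanol | OCC[C@]1(C)CCc2c(C)cc(O[Si](C(C)C)(C(C)C)C(C)C)cc2O1 | intermediate
10 | (2S)-2-(2-iodoethyl)-2,5-dimethyl-7-(triisopropylsilyloxy)chromane | ICC[C@]1(C)CCc2c(C)cc(O[Si](C(C)C)(C(C)C)C(C)C)cc2O1 | intermediate
11 | pent-4-yn-1-ol | C#CCCCO | starting material
12 | alkenylalane, [(1E)-5-(dimethylalumanyloxy)-2-methylpent-1-enyl]dimethylalane | C[Al](C)OCCC/C(C)=C/[Al](C)C | intermediate
13 | (E)-5-iodo-4-methylpent-4-en-1-ol | OCCC/C(C)=C/I | intermediate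
14 | (E)-5-iodo-4-methylpent-4-enal | O=CCC/C(C)=C/I | intermediate
15 | methyl 2-[bis(2,2,2-trifluoroethoxy)phosphoryl]acetate | COC(=O)CP(=O)(OCC(F)(F)F)OCC(F)(F)F | starting material
16 | potassium anion of 15 | [K+].COC(=O)[CH-]P(=O)(OCC(F)(F)F)OCC(F)(F)F | intermediate
17 | methyl 2-[bis(2,2,2-trifluoroethoxy)phosphoryl]propanoate (racemic) | COC(=O)C(C)P(=O)(OCC(F)(F)F)OCC(F)(F)F | intermediate
18 | potassium anion of 17 | [K+].COC(=O)[C-](C)P(=O)(OCC(F)(F)F)OCC(F)(F)F | intermediate
19 | methyl (2Z,6E)-7-iodo-2,6-dimethylhepta-2,6-dienoate | COC(=O)/C(C)=C\CC/C(C)=C/I | intermediate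
20 | alkylzinc iodide of 10 (C2 as in 10) | I[Zn]CC[C@]1(C)CCc2c(C)cc(O[Si](C(C)C)(C(C)C)C(C)C)cc2O1 | intermediate
21 | methyl (2Z,6E)-9-[(2R)-2,5-dimethyl-7-(triisopropylsilyloxy)chroman-2-yl]-2,6-dimethylnona-2,6-dienoate | COC(=O)/C(C)=C\CC/C(C)=C/CC[C@]1(C)CCc2c(C)cc(O[Si](C(C)C)(C(C)C)C(C)C)cc2O1 | intermediate
22 | methyl (2Z,6E)-9-[(2R)-7-hydroxy-2,5-dimethylchroman-2-yl]-2,6-dimethylnona-2,6-dienoate | COC(=O)/C(C)=C\CC/C(C)=C/CC[C@]1(C)CCc2c(C)cc(O)cc2O1 | target

## Step count and risks

Total step count: 11.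
Longest linear sequence: 7 steps (steps 1, 2, 3, 4, 5, 10 and 11, from compound 1).

**Step 2 (key step).**
- Risk: the vinylogous aldol addition to the electron-rich, ortho-substituted aldehyde may be slow. That would leave room for self-condensation of 3 and for a competing oxa-Michael/α-aldol condensation. Reversible oxa-Michael addition could also erode the facial selectivity.
- Fallback: it sets out from 2 and comes back at 9. It closes ring B at the same O1–C2 bond by an enantioselective domino Wacker cyclisation/methoxycarbonylation under divalent palladium catalysis.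
- Wittig reaction of 2 with Ph3P=CHC(O)CH3 should give the enone (E)-4-[2-hydroxy-6-methyl-4-(triisopropylsilyloxy)phenyl]but-3-en-2-one F1.
- Hydrogenation (H2, Pd/C, EtOAc) should give the ketone 4-[2-hydroxy-6-methyl-4-(triisopropylsilyloxy)phenyl]butan-2-one F2.
- Methylenation with excess Ph3P=CH2 should give the alkenyl phenol 3-methyl-2-(3-methylbut-3-en-1-yl)-5-(triisopropylsilyloxy)phenol F3.
- The cyclisation uses Pd(OCOCF3)2, the ligand (S,S)-Bn-BOXAX ((S)-2,2'-bis[(4S)-4-benzyl-4,5-dihydrooxazol-2-yl]-1,1'-binaphthyl), p-benzoquinone, CO (1 atm) and MeOH. O1 should add to the 1,1-disubstituted alkene under ligand control, and the alkylpalladium species, which has no β-hydrogen, should be captured as the ester methyl 2-[(2S)-2,5-dimethyl-7-(triisopropylsilyloxy)chroman-2-yl]acetate F4.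
- i-Bu2AlH then reduces F4 to 9.

**Step 10.**
- Risk: zinc insertion may be sluggish. Protodemetalation or β-hydride elimination may occur at the alkylpalladium stage. The Z enoate may lose geometric purity during the coupling.
- Fallback: it sets out from 10 and 13 and comes back at 21. It uses boron instead of zinc and installs the enoate only after the coupling.
- Iodine–lithium exchange of 10 (t-BuLi, Et2O, -78 °C) should give the alkyllithium 2-[2,5-dimethyl-7-(triisopropylsilyloxy)chroman-2-yl]ethyllithium F5.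
- 9-Methoxy-9-borabicyclo[3.3.1]nonane converts it into the lithium B-alkyl-B-methoxy borate F6.
- B-alkyl Suzuki–Miyaura coupling with the ester-free iodide 13 (PdCl2(dppf), K3PO4, DMF/H2O, rt) should give the alcohol (4E)-7-[(2R)-2,5-dimethyl-7-(triisopropylsilyloxy)chroman-2-yl]-4-methylhept-4-en-1-ol F7.
- Oxidation as in step 7 gives the aldehyde (4E)-7-[(2R)-2,5-dimethyl-7-(triisopropylsilyloxy)chroman-2-yl]-4-methylhept-4-enal F8.
- Still–Gennari olefination with 18, as in step 9, gives 21.

**Step 4.**
- Risk: the reduction may stall after the primary hydroxyl captures the C4 cation. The cation may alkylate a second electron-rich arene. The acid may strip the silyl group.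
- Fallback: it sets out from 7, comes back at 9 and replaces steps 3 and 4. It uses hydrogenolysis instead of a free cation.
- Oxidation of the lactol (PhI(OAc)2, TEMPO, CH2Cl2) should give the bridged lactone (2S,6S)-2,7-dimethyl-9-(triisopropylsilyloxy)-2H,6H-2,6-methano-1,5-benzodioxocin-4(3H)-one F9.
- Hydrogenolysis of its benzylic ester C4–O bond (H2, Pd/C, EtOAc) opens ring C and should give the acid 2-[(2S)-2,5-dimethyl-7-(triisopropylsilyloxy)chroman-2-yl]acetic acid F10.
- BH3·SMe2 in THF then reduces F10 to 9.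

## Further compounds

F1 | step 2 | (E)-4-[2-hydroxy-6-methyl-4-(triisopropylsilyloxy)phenyl]but-3-en-2-one | CC(=O)/C=C/c1c(C)cc(O[Si](C(C)C)(C(C)C)C(C)C)cc1O
F2 | step 2 | 4-[2-hydroxy-6-methyl-4-(triisopropylsilyloxy)phenyl]butan-2-one | CC(=O)CCc1c(C)cc(O[Si](C(C)C)(C(C)C)C(C)C)cc1O
F3 | step 2 | 3-methyl-2-(3-methylbut-3-en-1-yl)-5-(triisopropylsilyloxy)phenol | C=C(C)CCc1c(C)cc(O[Si](C(C)C)(C(C)C)C(C)C)cc1O
F4 | step 2 | methyl 2-[(2S)-2,5-dimethyl-7-(triisopropylsilyloxy)chroman-2-yl]acetate | COC(=O)C[C@]1(C)CCc2c(C)cc(O[Si](C(C)C)(C(C)C)C(C)C)cc2O1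
F5 | step 10 | 2-[2,5-dimethyl-7-(triisopropylsilyloxy)chroman-2-yl]ethyllithium (C2 as in 10) | [Li]CC[C@]1(C)CCc2c(C)cc(O[Si](C(C)C)(C(C)C)C(C)C)cc2O1
F6 | step 10 | lithium B-alkyl-B-methoxy-9-borabicyclo[3.3.1]nonane borate of F5 (C2 as in 10) | [Li+].CO[B-]1(CC[C@]2(C)CCc3c(C)cc(O[Si](C(C)C)(C(C)C)C(C)C)cc3O2)C2CCCC1CCC2
F7 | step 10 | (4E)-7-[(2R)-2,5-dimethyl-7-(triisopropylsilyloxy)chroman-2-yl]-4-methylhept-4-en-1-ol | OCCC/C(C)=C/CC[C@]1(C)CCc2c(C)cc(O[Si](C(C)C)(C(C)C)C(C)C)cc2O1
F8 | step 10 | (4E)-7-[(2R)-2,5-dimethyl-7-(triisopropylsilyloxy)chroman-2-yl]-4-methylhept-4-enal | O=CCC/C(C)=C/CC[C@]1(C)CCc2c(C)cc(O[Si](C(C)C)(C(C)C)C(C)C)cc2O1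
F9 | step 4 | (2S,6S)-2,7-dimethyl-9-(triisopropylsilyloxy)-2H,6H-2,6-methano-1,5-benzodioxocin-4(3H)-one | C[C@]12C[C@H](OC(=O)C1)c1c(C)cc(O[Si](C(C)C)(C(C)C)C(C)C)cc1O2
F10 | step 4 | 2-[(2S)-2,5-dimethyl-7-(triisopropylsilyloxy)chroman-2-yl]acetic acid | OC(=O)C[C@]1(C)CCc2c(C)cc(O[Si](C(C)C)(C(C)C)C(C)C)cc2O1
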